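**Plan**
- Retrosynthesis cuts, in order: the exocyclic Cα=CH alkene (cross-metathesis), the lactone O–Cγ bond (palladium allylic substitution), the Cα–Cβ bond (Morita–Baylis–Hillman), and in the side chain the C8–C9 bond (allylboration), the C8 acetate and the C1 ester.
- Forward: 2-methylbut-3-en-2-ol → tertiary methyl carbonate → (E)-enal → Baylis–Hillman adduct → silyl ether → acid → palladium lactonisation, which closes the only ring. The nerol-derived homoallylic acetate is then joined by cross-metathesis and the silyl group is removed.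
- Enabling feature: the lactone γ-carbon is an allylic C–O centre whose 2-methylprop-1-enyl group ends in a CMe2 carbon. An η3-allylpalladium unit over Cγ–CH–CMe2 can change faces at that symmetric terminus before the five-membered ring closes.
- Stereochemistry: Cβ from the β-isocupreidine Baylis–Hillman reaction; Cγ (trans) from the key step under control of Cβ; C8 from reagent-controlled allylboration. The 2Z alkene comes from nerol, 6E from SeO2 oxidation, the enoate E from the acid, and the alkylidene E from the metathesis.

Key step: step 6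

Remark: the facial preferences of β-isocupreidine (R-carbinol) and of the (+)-α-pinene-derived allylborane (S-carbinol when the aldehyde substituent outranks allyl) are assumed to carry over from simpler aldehydes to enals 5 and 16.

**Step 1**
Reactants: 1 2-methylbut-3-en-2-ol
Product: 3 methyl 2-methylbut-3-en-2-yl carbonate, via lithium 2-methylbut-3-en-2-olate 2 (not isolated)
Conditions: n-BuLi (1.05 equiv), THF, −78 °C; ClCO2Me, −78 °C → rt
Reagents that add atoms: methyl chloroformate, COC(=O)Cl
Why: O-acylation of the preformed lithium tertiary alkoxide with a chloroformate is the standard carbonate synthesis for hindered tertiary allylic alcohols and touches no stereo element.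

**Step 2**
Reactants: 3 methyl 2-methylbut-3-en-2-yl carbonate; 4 (E)-but-2-enal (crotonaldehyde, 4 equiv)
Product: 5 methyl (E)-2-methyl-5-oxopent-3-en-2-yl carbonate
Conditions: second-generation Hoveyda–Grubbs catalyst RuCl2(SIMes)(=CH-C6H4-2-OiPr) (5 mol%), CH2Cl2, 40 °C
Reagents that add atoms: none
Why: olefin cross-metathesis of the hindered, non-dimerising vinyl group of 3 with an excess of the enal partner is a well-used route to γ-branched (E)-enals, propene being lost and the E geometry being the thermodynamic one.

**Step 3**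
Reactants: 5 methyl (E)-2-methyl-5-oxopent-3-en-2-yl carbonate; 6 1,1,1,3,3,3-hexafluoropropan-2-yl acrylate
Product: 7 1,1,1,3,3,3-hexafluoropropan-2-yl (3R,4E)-3-hydroxy-6-(methoxycarbonyloxy)-6-methyl-2-methylidenehept-4-enoate
Conditions: β-isocupreidine (10 mol%), 6 (1.3 equiv), DMF, −55 °C
Reagents that add atoms: none
Why: asymmetric Morita–Baylis–Hillman reaction, in which the quinuclidine nitrogen of β-isocupreidine adds to the very electrophilic fluorinated acrylate and its phenolic hydroxyl directs the 1,2-aldol step to one aldehyde face, the face that with this catalyst delivers the (R)-carbinol.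

**Step 4**
Reactants: 7 the (3R)-Baylis–Hillman alcohol
Product: 8 1,1,1,3,3,3-hexafluoropropan-2-yl (3R,4E)-3-(tert-butyldimethylsilyloxy)-6-(methoxycarbonyloxy)-6-methyl-2-methylidenehept-4-enoate
Conditions: TBSOTf, 2,6-lutidine, CH2Cl2, −78 °C
Reagents that add atoms: tert-butyldimethylsilyl trifluoromethanesulfonate, CC(C)(C)[Si](C)(C)OS(=O)(=O)C(F)(F)F
Why: a silyl triflate with a hindered pyridine base silylates the secondary allylic alcohol at low temperature without disturbing the activated ester or the tertiary carbonate (standard silyl ether formation).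

**Step 5**
Reactants: 8 the silylated hexafluoroisopropyl ester
Product: 10 (3R,4E)-3-(tert-butyldimethylsilyloxy)-6-(methoxycarbonyloxy)-6-methyl-2-methylidenehept-4-enoic acid, via lithium carboxylate salt 9 (not isolated)
Conditions: LiOH·H2O (1.1 equiv), THF–H2O, 0 °C; then cold 1 M HCl to pH 4
Reagents that add atoms: lithium hydroxide, [Li+].[OH-]
Why: saponification is chemoselective because the hexafluoroisopropyl ester is far more electrophilic than the tertiary alkyl methyl carbonate, so one equivalent of hydroxide at 0 °C should cleave only the ester before mild acidification.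

**Step 6**
Reactants: 10 the (3R)-2-methylidene-3-silyloxy acid carrying the (E)-allylic tertiary methyl carbonate
Product: 11 (4S,5R)-4-(tert-butyldimethylsilyloxy)-3-methylidene-5-(2-methylprop-1-en-1-yl)oxolan-2-one (trans lactone)
Conditions: Pd2(dba)3·CHCl3 (2.5 mol%), PPh3 (12 mol%), THF, rt → 40 °C, no added base
Reagents that add atoms: none
Why: Zerovalent palladium ionises the tertiary allylic methyl carbonate anti to the leaving group, CO2 and methoxide are lost and the methoxide deprotonates the acid, giving a zwitterionic η3-allylpalladium carboxylate over C4–C5–C6 whose carboxylate oxygen attacks the secondary terminus C4 on the face opposite palladium to form the O–Cγ bond. The closest known reaction type is the palladium-catalysed intramolecular allylic substitution by carboxylates (Tsuji–Trost lactonisation to γ-alkenyl butyrolactones) run where the allyl complexes equilibrate by π–σ–π isomerisation. The single ring closes in a 5-exo mode with the C5=C6 double bond left outside the ring, and attack at the CMe2 terminus is excluded because it would need a seven-membered lactone holding an E alkene, which secures the regioselectivity. The new γ-stereocentre is controlled by the existing (R)-silyloxy β-stereocentre: since the CMe2 terminus bears two identical methyl groups, η3–η1–η3 slippage there carries palladium from one allyl face to the other without changing the complex, so the two diastereomeric complexes interconvert and the one cyclising with the allyl unit anti to the bulky silyloxy group should react faster. The step needs trans diastereoselectivity, and this is backed thermodynamically because the product is itself an allylic carboxylate that zerovalent palladium can re-ionise, letting any cis lactone drain to the trans isomer. Base is omitted so that the acrylic acid unit is not exposed to conjugate addition.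

**Step 7**
Reactants: 12 nerol; 13 (E)-3-methylpent-2-enoic acid
Product: 14 (2Z)-3,7-dimethylocta-2,6-dien-1-yl (2E)-3-methylpent-2-enoate
Conditions: DCC, DMAP (10 mol%), CH2Cl2, 0 °C → rt
Reagents that add atoms: none
Why: Steglich esterification (carbodiimide activation with DMAP acyl transfer) joins a primary allylic alcohol and a β,β-disubstituted acrylic acid under neutral conditions that leave both alkene geometries untouched.

**Step 8**
Reactants: 14 the neryl ester
Product: 15 (2Z,6E)-8-hydroxy-3,7-dimethylocta-2,6-dien-1-yl (2E)-3-methylpent-2-enoate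
Conditions: SeO2 (0.3 equiv), t-BuOOH (3 equiv), salicylic acid (10 mol%), CH2Cl2, rt
Reagents that add atoms: tert-butyl hydroperoxide, CC(C)(C)OO (terminal oxygen source); selenium dioxide, O=[Se]=O (oxygen carrier)
Why: catalytic SeO2/t-BuOOH allylic oxidation (ene reaction then [2,3]-sigmatropic shift) is selective for the E-methyl group of the distal trisubstituted alkene, the 2,3-alkene and the enoate alkene being deactivated by their ester groups, so the 6E allylic alcohol should result and any over-oxidised enal converges in the next step.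

**Step 9**
Reactants: 15 the 8-hydroxy ester
Product: 16 (2Z,6E)-3,7-dimethyl-8-oxoocta-2,6-dien-1-yl (2E)-3-methylpent-2-enoate
Conditions: MnO2 (15 equiv), CH2Cl2, rt
Reagents that add atoms: none
Why: MnO2 oxidises allylic alcohols selectively to enals under neutral conditions without isomerising the alkenes.

**Step 10**
Reactants: 16 the 8-oxo ester
Product: 18 (2Z,6E,8S)-8-hydroxy-3,7-dimethylundeca-2,6,10-trien-1-yl (2E)-3-methylpent-2-enoate, via diisopinocampheylborinate ester 17 (not isolated)
Conditions: (−)-Ipc2BOMe, allylMgBr, Et2O, −78 °C → rt; then 16, −78 °C; NaBO3·4H2O, THF–H2O, rt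
Reagents that add atoms: allylmagnesium bromide, C=CC[Mg]Br; (−)-B-methoxydiisopinocampheylborane, COB([C@@H]1C[C@@H]2C[C@@H](C2(C)C)[C@H]1C)[C@@H]1C[C@@H]2C[C@@H](C2(C)C)[C@H]1C (its atoms stay only in 17)
Why: Brown allylboration through a chair Zimmerman–Traxler transition state adds the allyl group 1,2 to the enal under reagent control, and the borane from (+)-α-pinene-derived (−)-Ipc2BOMe gives the (S)-carbinol with aldehydes whose substituent outranks allyl, while the mild perborate work-up spares the ester.

**Step 11**
Reactants: 18 the (8S)-homoallylic alcohol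
Product: 19 (2Z,6E,8S)-8-acetoxy-3,7-dimethylundeca-2,6,10-trien-1-yl (2E)-3-methylpent-2-enoate
Conditions: Ac2O, pyridine, DMAP (cat.), CH2Cl2, 0 °C → rt
Reagents that add atoms: acetic anhydride, CC(=O)OC(C)=O
Why: DMAP-catalysed acetylation of a secondary allylic alcohol proceeds with retention at the stereocentre (standard acylation).

**Step 12**
Reactants: 11 the trans α-methylidene lactone; 19 the homoallylic acetate (2 equiv)
Product: 20 (2Z,6E,8S)-8-acetoxy-10-[(3E,4S,5R)-4-(tert-butyldimethylsilyloxy)-5-(2-methylprop-1-en-1-yl)-2-oxooxolan-3-ylidene]-3,7-dimethyldeca-2,6-dien-1-yl (2E)-3-methylpent-2-enoate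
Conditions: second-generation Hoveyda–Grubbs catalyst RuCl2(SIMes)(=CH-C6H4-2-OiPr) (10 mol%), 2,6-dichloro-1,4-benzoquinone (20 mol%), CH2Cl2, 40 °C, argon sweep
Reagents that add atoms: none
Why: olefin cross-metathesis of an α-methylene-γ-butyrolactone with a terminal alkene is established with this catalyst in the presence of a benzoquinone that suppresses ruthenium hydride isomerisation to the butenolide; the vinyl group of 19 is the only readily initiating alkene, the trisubstituted alkenes of both partners being much slower, and the E-alkylidene (chain away from the lactone carbonyl) should be favoured.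

**Step 13**
Reactants: 20 the silyl-protected coupling product
Product: 21 (2Z,6E,8S)-8-acetoxy-10-[(3E,4S,5R)-4-hydroxy-5-(2-methylprop-1-en-1-yl)-2-oxooxolan-3-ylidene]-3,7-dimethyldeca-2,6-dien-1-yl (2E)-3-methylpent-2-enoate (CNP0168501.1)
Conditions: HF·pyridine, pyridine, THF, 0 °C → rt
Reagents that add atoms: none
Why: buffered HF·pyridine cleaves the secondary silyl ether by fluoride attack at silicon without affecting the acetate, the two other esters or the alkylidene lactone.

**Compound list**
1 | 2-methylbut-3-en-2-ol | C=CC(C)(C)O | starting material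
2 | lithium 2-methylbut-3-en-2-olate (formed in situ) | [Li+].[O-]C(C)(C)C=C | intermediate
3 | methyl 2-methylbut-3-en-2-yl carbonate | COC(=O)OC(C)(C)C=C | intermediate
4 | (E)-but-2-enal (crotonaldehyde) | C/C=C/C=O | starting material
5 | methyl (E)-2-methyl-5-oxopent-3-en-2-yl carbonate | COC(=O)OC(C)(C)/C=C/C=O | intermediate
6 | 1,1,1,3,3,3-hexafluoropropan-2-yl acrylate | C=CC(=O)OC(C(F)(F)F)C(F)(F)F | starting material
7 | 1,1,1,3,3,3-hexafluoropropan-2-yl (3R,4E)-3-hydroxy-6-(methoxycarbonyloxy)-6-methyl-2-methylidenehept-4-enoate | C=C(C(=O)OC(C(F)(F)F)C(F)(F)F)[C@H](O)/C=C/C(C)(C)OC(=O)OC | intermediate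
8 | 1,1,1,3,3,3-hexafluoropropan-2-yl (3R,4E)-3-(tert-butyldimethylsilyloxy)-6-(methoxycarbonyloxy)-6-methyl-2-methylidenehept-4-enoate | C=C(C(=O)OC(C(F)(F)F)C(F)(F)F)[C@H](O[Si](C)(C)C(C)(C)C)/C=C/C(C)(C)OC(=O)OC | intermediate
9 | lithium (3R,4E)-3-(tert-butyldimethylsilyloxy)-6-(methoxycarbonyloxy)-6-methyl-2-methylidenehept-4-enoate (formed in situ) | [Li+].[O-]C(=O)C(=C)[C@H](O[Si](C)(C)C(C)(C)C)/C=C/C(C)(C)OC(=O)OC | intermediate
10 | (3R,4E)-3-(tert-butyldimethylsilyloxy)-6-(methoxycarbonyloxy)-6-methyl-2-methylidenehept-4-enoic acid | OC(=O)C(=C)[C@H](O[Si](C)(C)C(C)(C)C)/C=C/C(C)(C)OC(=O)OC | intermediate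
11 | (4S,5R)-4-(tert-butyldimethylsilyloxy)-3-methylidene-5-(2-methylprop-1-en-1-yl)oxolan-2-one | C=C1C(=O)O[C@H](C=C(C)C)[C@H]1O[Si](C)(C)C(C)(C)C | intermediate
12 | nerol, (2Z)-3,7-dimethylocta-2,6-dien-1-ol | OC/C=C(/C)CCC=C(C)C | starting material
13 | (E)-3-methylpent-2-enoic acid | CC/C(C)=C/C(=O)O | starting material
14 | (2Z)-3,7-dimethylocta-2,6-dien-1-yl (2E)-3-methylpent-2-enoate | CC/C(C)=C/C(=O)OC/C=C(/C)CCC=C(C)C | intermediate
15 | (2Z,6E)-8-hydroxy-3,7-dimethylocta-2,6-dien-1-yl (2E)-3-methylpent-2-enoate | CC/C(C)=C/C(=O)OC/C=C(/C)CC/C=C(\C)CO | intermediate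
16 | (2Z,6E)-3,7-dimethyl-8-oxoocta-2,6-dien-1-yl (2E)-3-methylpent-2-enoate | CC/C(C)=C/C(=O)OC/C=C(/C)CC/C=C(\C)C=O | intermediate
17 | (2Z,6E,8S)-8-[bis(isopinocampheyl)boranyloxy]-3,7-dimethylundeca-2,6,10-trien-1-yl (2E)-3-methylpent-2-enoate (formed in situ) | CC/C(C)=C/C(=O)OC/C=C(/C)CC/C=C(\C)[C@H](CC=C)OB([C@@H]1C[C@@H]2C[C@@H](C2(C)C)[C@H]1C)[C@@H]1C[C@@H]2C[C@@H](C2(C)C)[C@H]1C | intermediate
18 | (2Z,6E,8S)-8-hydroxy-3,7-dimethylundeca-2,6,10-trien-1-yl (2E)-3-methylpent-2-enoate | CC/C(C)=C/C(=O)OC/C=C(/C)CC/C=C(\C)[C@H](CC=C)O | intermediate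
19 | (2Z,6E,8S)-8-acetoxy-3,7-dimethylundeca-2,6,10-trien-1-yl (2E)-3-methylpent-2-enoate | CC/C(C)=C/C(=O)OC/C=C(/C)CC/C=C(\C)[C@H](CC=C)OC(C)=O | intermediate
20 | (2Z,6E,8S)-8-acetoxy-10-[(3E,4S,5R)-4-(tert-butyldimethylsilyloxy)-5-(2-methylprop-1-en-1-yl)-2-oxooxolan-3-ylidene]-3,7-dimethyldeca-2,6-dien-1-yl (2E)-3-methylpent-2-enoate | CC/C(C)=C/C(=O)OC/C=C(/C)CC/C=C(\C)[C@H](C/C=C1/C(=O)O[C@H](C=C(C)C)[C@H]1O[Si](C)(C)C(C)(C)C)OC(C)=O | intermediate
21 | (2Z,6E,8S)-8-acetoxy-10-[(3E,4S,5R)-4-hydroxy-5-(2-methylprop-1-en-1-yl)-2-oxooxolan-3-ylidene]-3,7-dimethyldeca-2,6-dien-1-yl (2E)-3-methylpent-2-enoate | CC/C(C)=C/C(=O)OC/C=C(/C)CC/C=C(\C)[C@H](C/C=C1/C(=O)O[C@H](C=C(C)C)[C@H]1O)OC(C)=O | target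

**Step count**
Total: 13 steps. Longest linear sequence: 8 steps (steps 1–6, 12, 13); the side-chain branch is 5 steps (7–11) before the union.

**Steps most likely to fail**

Step 12. The metathesis may stall at the hindered, electron-poor 1,1-disubstituted methylene next to the silyloxy group, the catalyst may engage the isobutenyl or chain trisubstituted alkenes, or E/Z control may be poor. The fallback replaces the intermolecular union by a silicon-tethered ring-closing metathesis. Setting out from lactone 11, HF·pyridine should give (4S,5R)-4-hydroxy-3-methylidene-5-(2-methylprop-1-en-1-yl)oxolan-2-one F1. Alcohol 18 is converted with iPr2SiCl2 and imidazole into its chlorosilyl ether and coupled with F1 to the mixed diisopropylsilylene bis-ether F2. Ring-closing metathesis at high dilution with the second-generation Hoveyda–Grubbs catalyst should close the eight-membered dioxasilacyclooctene F3, whose ring forces C9 and the lactone β-carbon cis on the new double bond, that is, the E-alkylidene. HF·pyridine then frees the diol F4. Acetylation of the more accessible side-chain carbinol (Ac2O, pyridine, low temperature) returns to the route at target 21; this last selectivity is the weak point of the fallback, since the ring hydroxyl is only moderately more hindered.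

Step 6. The π-allyl complex may lose a β-hydrogen from a methyl group to give a diene, or face exchange at the tertiary terminus may be too slow for good trans selectivity. The fallback builds the γ-carbon by carbonyl addition instead. Setting out from silyl ether 8, ozonolysis of the disubstituted alkene (the acrylate alkene being far less reactive toward ozone; Me2S work-up) should give 1,1,1,3,3,3-hexafluoropropan-2-yl (S)-3-(tert-butyldimethylsilyloxy)-2-methylidene-4-oxobutanoate F5. Nozaki–Hiyama–Kishi addition of 1-bromo-2-methylprop-1-ene (CrCl2, catalytic NiCl2, DMF) should follow Felkin–Anh (anti) selectivity to the γ-hydroxy ester F6, which closes onto the activated hexafluoroisopropyl ester and so comes back to the route at lactone 11.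

Step 3. The hindered, γ-oxygenated enal may react slowly, be consumed as the dioxanone by-product, or give eroded enantioselectivity. The fallback is an auxiliary-controlled aldol with an acrylate-anion surrogate. (S)-4-Benzyloxazolidin-2-one is acylated with 3-(phenylselanyl)propanoyl chloride to (S)-4-benzyl-3-[3-(phenylselanyl)propanoyl]oxazolidin-2-one F7. Its dibutylboron enolate (Bu2BOTf, iPr2NEt, CH2Cl2, −78 °C) should add to enal 5 to give the syn-aldol F8 with the (3R)-carbinol. Silylation (TBSOTf, 2,6-lutidine) gives the silyl ether F9. LiOH/H2O2 then oxidises selenium, the selenoxide eliminates to unveil the α-methylidene group and the auxiliary is cleaved, coming back to the route at acid 10.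

**Further compounds**
F1 | step 12 | (4S,5R)-4-hydroxy-3-methylidene-5-(2-methylprop-1-en-1-yl)oxolan-2-one | C=C1C(=O)O[C@H](C=C(C)C)[C@H]1O
F2 | step 12 | (2Z,6E,8S)-8-[diisopropyl{[(3S,4R... lactone)]oxy}silyl]oxy ether: mixed diisopropylsilylene bis-ether of alcohol 18 and hydroxy lactone F1 | CC/C(C)=C/C(=O)OC/C=C(/C)CC/C=C(\C)[C@H](CC=C)O[Si](C(C)C)(C(C)C)O[C@@H]1[C@@H](C=C(C)C)OC(=O)C1=C
F3 | step 12 | eight-membered diisopropyl-dioxasilacyclooctene fused to the lactone at Cα–Cβ, carrying the (E)-alkylidene bond inside the ring and the dienyl ester chain at C8 | CC/C(C)=C/C(=O)OC/C=C(/C)CC/C=C(\C)[C@@H]1C/C=C2/C(=O)O[C@H](C=C(C)C)[C@H]2O[Si](C(C)C)(C(C)C)O1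
F4 | step 12 | (2Z,6E,8S)-8-hydroxy-10-[(3E,4S,5R)-4-hydroxy-5-(2-methylprop-1-en-1-yl)-2-oxooxolan-3-ylidene]-3,7-dimethyldeca-2,6-dien-1-yl (2E)-3-methylpent-2-enoate | CC/C(C)=C/C(=O)OC/C=C(/C)CC/C=C(\C)[C@H](C/C=C1/C(=O)O[C@H](C=C(C)C)[C@H]1O)O
F5 | step 6 | 1,1,1,3,3,3-hexafluoropropan-2-yl (S)-3-(tert-butyldimethylsilyloxy)-2-methylidene-4-oxobutanoate | C=C(C(=O)OC(C(F)(F)F)C(F)(F)F)[C@H](O[Si](C)(C)C(C)(C)C)C=O
F6 | step 6 | 1,1,1,3,3,3-hexafluoropropan-2-yl (3S,4R)-3-(tert-butyldimethylsilyloxy)-4-hydroxy-6-methyl-2-methylidenehept-5-enoate | C=C(C(=O)OC(C(F)(F)F)C(F)(F)F)[C@H](O[Si](C)(C)C(C)(C)C)[C@H](O)C=C(C)C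
F7 | step 3 | (S)-4-benzyl-3-[3-(phenylselanyl)propanoyl]oxazolidin-2-one | O=C1OC[C@H](Cc2ccccc2)N1C(=O)CC[Se]c1ccccc1
F8 | step 3 | (S)-4-benzyl-3-[(2S,3R,4E)-3-hydroxy-6-(methoxycarbonyloxy)-6-methyl-2-[(phenylselanyl)methyl]hept-4-enoyl]oxazolidin-2-one | O=C1OC[C@H](Cc2ccccc2)N1C(=O)[C@@H](C[Se]c1ccccc1)[C@H](O)/C=C/C(C)(C)OC(=O)OC
F9 | step 3 | (S)-4-benzyl-3-[(2S,3R,4E)-3-(tert-butyldimethylsilyloxy)-6-(methoxycarbonyloxy)-6-methyl-2-[(phenylselanyl)methyl]hept-4-enoyl]oxazolidin-2-one | O=C1OC[C@H](Cc2ccccc2)N1C(=O)[C@@H](C[Se]c1ccccc1)[C@H](O[Si](C)(C)C(C)(C)C)/C=C/C(C)(C)OC(=O)OC
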